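**Plan**
- **Cuts, in retrosynthetic order:** the two O–acetyl bonds on ring B; the C5–O bond of ring A (key cut, back to the 5-deoxyflavone); the acetyl/benzyl exchange at O2' and O4'; the O3–CH3 bond; O1–C2 and C3–O of ring C; the Cα=Cβ bond of the chalcone.
- **Forward:** rings A and B enter as an acetophenone and a benzaldehyde and are joined by aldol condensation. Ring C then closes oxidatively to the flavonol, O3 is methylated, benzyl is swapped for acetyl, C5 is oxygenated, and the acetates are removed.
- **Enabling feature:** ring A of the 7,8-dimethoxy-5-deoxyflavone has only C5–H and C6–H, and C5–H alone lies peri to the C4 carbonyl oxygen of ring C. A metal held on that oxygen therefore reaches C5 through the five-membered array O–C4–C4a–C5–metal. Leaving O5 out until then also keeps the chalcone free of a 6'-substituent.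
- **Stereochemistry:** the target has no stereocentre. The chalcone alkene is E by thermodynamic control, and the transient C2/C3 centres vanish when ring C becomes the pyranone.

Key step: step 8

Remark: the dihydroflavonol passed through in the ring C closure is racemic, and its SMILES shows one enantiomer of the trans pair. The same holds for the oxiranes of the fallbacks.

**Step 1**
Reactants: 1 2,4,5-trimethoxybenzaldehyde
Product: 2 2,4-dihydroxy-5-methoxybenzaldehyde
Conditions: AlCl3 (excess), CH2Cl2, 0 °C → rt; then ice-water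
Reagents that add atoms: none
Why: Lewis-acid aryl methyl ether cleavage, in which AlCl3 on the aldehyde oxygen activates only the conjugated ortho and para methoxy groups for SN2 removal of methyl by chloride, while the meta 5-methoxy group lacks this activation and should stay.

**Step 2**
Reactants: 2 2,4-dihydroxy-5-methoxybenzaldehyde
Product: 3 2,4-bis(benzyloxy)-5-methoxybenzaldehyde
Conditions: BnBr (2.4 equiv), K2CO3, DMF, 60 °C
Reagents that add atoms: benzyl bromide, BrCc1ccccc1
Why: Williamson ether synthesis, with warming in DMF enough to alkylate the hydrogen-bonded 2-hydroxyl as well, giving ethers that withstand the alkaline steps ahead.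

**Step 3**
Reactants: 3 2,4-bis(benzyloxy)-5-methoxybenzaldehyde; 4 2-hydroxy-3,4-dimethoxyacetophenone
Product: 5 (E)-3-[2,4-bis(benzyloxy)-5-methoxyphenyl]-1-(2-hydroxy-3,4-dimethoxyphenyl)prop-2-en-1-one
Conditions: KOH (excess), EtOH, rt; then aq HCl
Reagents that add atoms: none
Why: Claisen–Schmidt condensation of the methyl ketone enolate with a non-enolisable aldehyde, where E1cB loss of water should give the conjugated, thermodynamically preferred E-enone.

**Step 4**
Reactants: 5 (E)-3-[2,4-bis(benzyloxy)-5-methoxyphenyl]-1-(2-hydroxy-3,4-dimethoxyphenyl)prop-2-en-1-one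
Product: 7 2-[2,4-bis(benzyloxy)-5-methoxyphenyl]-3-hydroxy-7,8-dimethoxy-4H-chromen-4-one, via rac-trans-dihydroflavonol 6 (not isolated)
Conditions: 30% H2O2, aq NaOH, MeOH/THF, 0 °C → rt; then aq HCl
Reagents that add atoms: hydrogen peroxide, OO
Why: Algar–Flynn–Oyamada oxidation, in which hydroperoxide oxygenates the enone, the 2'-phenoxide closes ring C at Cβ to give 6, and alkaline peroxide dehydrogenates 6 to the flavonol (erasing both transient stereocentres); the lack of a 6'-substituent keeps attack at Cα, the aurone path, minor.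

**Step 5**
Reactants: 7 2-[2,4-bis(benzyloxy)-5-methoxyphenyl]-3-hydroxy-7,8-dimethoxy-4H-chromen-4-one
Product: 8 2-[2,4-bis(benzyloxy)-5-methoxyphenyl]-3,7,8-trimethoxy-4H-chromen-4-one
Conditions: MeI, K2CO3, acetone, reflux
Reagents that add atoms: iodomethane, CI
Why: Williamson O-methylation of the enolic 3-hydroxyl, the only free hydroxyl in the molecule, so no selectivity is required.

**Step 6**
Reactants: 8 2-[2,4-bis(benzyloxy)-5-methoxyphenyl]-3,7,8-trimethoxy-4H-chromen-4-one
Product: 9 2-(2,4-dihydroxy-5-methoxyphenyl)-3,7,8-trimethoxy-4H-chromen-4-one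
Conditions: H2 (1 atm), 10% Pd/C, EtOAc/MeOH, rt
Reagents that add atoms: none
Why: Catalytic hydrogenolysis of aryl benzyl ethers, which at ambient pressure should leave the fully substituted C2=C3 bond of the pyranone and the aryl methyl ethers intact.

**Step 7**
Reactants: 9 2-(2,4-dihydroxy-5-methoxyphenyl)-3,7,8-trimethoxy-4H-chromen-4-one
Product: 10 2-(2,4-diacetoxy-5-methoxyphenyl)-3,7,8-trimethoxy-4H-chromen-4-one
Conditions: Ac2O, pyridine, DMAP (cat.), rt
Reagents that add atoms: acetic anhydride, CC(=O)OC(C)=O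
Why: Nucleophile-catalysed O-acylation of both phenols, replacing acid- and oxidant-labile benzyl ethers with electron-withdrawing esters that deactivate ring B for the oxidation to come.

**Step 8**
Reactants: 10 2-(2,4-diacetoxy-5-methoxyphenyl)-3,7,8-trimethoxy-4H-chromen-4-one
Product: 12 2-(2,4-diacetoxy-5-methoxyphenyl)-5-hydroxy-3,7,8-trimethoxy-4H-chromen-4-one, via 5-O-trifluoroacetate 11 (not isolated)
Conditions: [RuCl2(p-cymene)]2 (5 mol %), PhI(OCOCF3)2 (2 equiv), CF3CO2H/(CF3CO)2O, 80 °C; then aq Na2S2O3, aq NaHCO3, rt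
Reagents that add atoms: [bis(trifluoroacetoxy)iodo]benzene, O=C(OI(OC(=O)C(F)(F)F)c1ccccc1)C(F)(F)F
Why: Chloride/trifluoroacetate exchange gives a divalent ruthenium trifluoroacetate that binds the C4 carbonyl oxygen and cleaves C5–H by carboxylate-assisted concerted metalation–deprotonation to the five-membered ruthenacycle O–C4–C4a–C5–Ru; PhI(OCOCF3)2 raises it to a tetravalent ruthenium trifluoroacetate, and C–O reductive elimination forms the C5–O bond as ester 11 and returns divalent ruthenium. The closest known reaction type is the ketone-directed ruthenium-catalysed ortho C–H oxygenation of aryl ketones, which has been applied at C5 of chromones and flavones. No ring closes and no stereocentre is formed. Site selectivity for C5–H over C6–H and over C3'–H and C6'–H of ring B is needed, and it is secured by chelation, since only C5–H is within reach of a metal on the C4 oxygen, C3 is blocked by methoxy, and C3'–H is wedged between two acetoxy groups. Chemoselectivity toward the trivalent iodine oxidant is also needed: the acetates and the protonated pyranone raise the oxidation potentials of rings B and A, and the anhydride keeps the new oxygen masked as the electron-poor trifluoroacetate, so the O5/O8 para-methoxyphenol is never exposed to oxidant. Residual oxidant is reduced before water cleaves 11 to the hydrogen-bonded phenol 12, and the aryl acetates should outlast the brief bicarbonate contact.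

**Step 9**
Reactants: 12 2-(2,4-diacetoxy-5-methoxyphenyl)-5-hydroxy-3,7,8-trimethoxy-4H-chromen-4-one
Product: 13 5,2',4'-trihydroxy-3,7,8,5'-tetramethoxyflavone
Conditions: K2CO3 (2.2 equiv), degassed MeOH, Ar, 0 °C → rt; then aq HCl
Reagents that add atoms: none
Why: Base-mediated transesterification (Zemplén-type methanolysis) cleaves aryl acetates much faster than it affects aryl methyl ethers or the pyranone, and excluding air protects the hydroquinone-type phenoxides of the product.

**Compound list**
1 | 2,4,5-trimethoxybenzaldehyde | COc1cc(OC)c(C=O)cc1OC | starting material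
2 | 2,4-dihydroxy-5-methoxybenzaldehyde | COc1cc(C=O)c(O)cc1O | intermediate
3 | 2,4-bis(benzyloxy)-5-methoxybenzaldehyde | COc1cc(C=O)c(OCc2ccccc2)cc1OCc1ccccc1 | intermediate
4 | 2-hydroxy-3,4-dimethoxyacetophenone | CC(=O)c1ccc(OC)c(OC)c1O | starting material
5 | (E)-3-[2,4-bis(benzyloxy)-5-methoxyphenyl]-1-(2-hydroxy-3,4-dimethoxyphenyl)prop-2-en-1-one | COc1cc(/C=C/C(=O)c2ccc(OC)c(OC)c2O)c(OCc2ccccc2)cc1OCc1ccccc1 | intermediate
6 | rac-(2R,3R)-2-[2,4-bis(benzyloxy)-5-methoxyphenyl]-3-hydroxy-7,8-dimethoxychroman-4-one (trans-dihydroflavonol, one enantiomer drawn, not isolated) | COc1cc([C@@H]2[C@H](C(=O)c3ccc(OC)c(OC)c3O2)O)c(OCc2ccccc2)cc1OCc1ccccc1 | intermediate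
7 | 2-[2,4-bis(benzyloxy)-5-methoxyphenyl]-3-hydroxy-7,8-dimethoxy-4H-chromen-4-one | COc1cc(-c2oc3c(OC)c(OC)ccc3c(=O)c2O)c(OCc2ccccc2)cc1OCc1ccccc1 | intermediate
8 | 2-[2,4-bis(benzyloxy)-5-methoxyphenyl]-3,7,8-trimethoxy-4H-chromen-4-one | COc1cc(-c2oc3c(OC)c(OC)ccc3c(=O)c2OC)c(OCc2ccccc2)cc1OCc1ccccc1 | intermediate
9 | 2-(2,4-dihydroxy-5-methoxyphenyl)-3,7,8-trimethoxy-4H-chromen-4-one | COc1cc(-c2oc3c(OC)c(OC)ccc3c(=O)c2OC)c(O)cc1O | intermediate
10 | 2-(2,4-diacetoxy-5-methoxyphenyl)-3,7,8-trimethoxy-4H-chromen-4-one | COc1cc(-c2oc3c(OC)c(OC)ccc3c(=O)c2OC)c(OC(C)=O)cc1OC(C)=O | intermediate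
11 | 2-(2,4-diacetoxy-5-methoxyphenyl)-3,7,8-trimethoxy-4-oxo-4H-chromen-5-yl trifluoroacetate (not isolated) | COc1cc(-c2oc3c(OC)c(OC)cc(OC(=O)C(F)(F)F)c3c(=O)c2OC)c(OC(C)=O)cc1OC(C)=O | intermediate
12 | 2-(2,4-diacetoxy-5-methoxyphenyl)-5-hydroxy-3,7,8-trimethoxy-4H-chromen-4-one | COc1cc(-c2oc3c(OC)c(OC)cc(O)c3c(=O)c2OC)c(OC(C)=O)cc1OC(C)=O | intermediate
13 | 5,2',4'-trihydroxy-3,7,8,5'-tetramethoxyflavone | COc1cc(-c2oc3c(OC)c(OC)cc(O)c3c(=O)c2OC)c(O)cc1O | target

**Step count**
Total steps: 9. Longest linear sequence: 9 steps (1 → 13); 4 is bought and enters at step 3.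

**Steps most likely to fail**

**Step 8.**
- What may go wrong:
  - single-electron oxidation of the methoxylated rings by the trivalent iodine reagent;
  - acyl exchange or loss of the acetates in the hot acid;
  - early hydrolysis of the 5-trifluoroacetate, followed by oxidative demethylation across O5/O8;
  - sequestration of ruthenium by chelation between the 3-methoxy and C4 carbonyl oxygens.
- Fallback: the C5 oxygen is brought in with the ring A building block and unmasked at the end by chelation-controlled demethylation. It sets out from 3 and comes back at 13. Aldehyde 3 is condensed (KOH, EtOH, rt) with purchased 2-hydroxy-3,4,6-trimethoxyacetophenone F1 to give (E)-3-[2,4-bis(benzyloxy)-5-methoxyphenyl]-1-(2-hydroxy-3,4,6-trimethoxyphenyl)prop-2-en-1-one F2. Alkaline peroxide would divert this 6'-methoxychalcone toward an aurone, so ring C is closed instead with catalytic I2 in DMSO at 120–130 °C, giving 2-[2,4-bis(benzyloxy)-5-methoxyphenyl]-5,7,8-trimethoxy-4H-chromen-4-one F3. Dimethyldioxirane in acetone/CH2Cl2 at 0 °C gives the racemic 2,3-epoxide F4, which a trace of p-TsOH isomerises to 2-[2,4-bis(benzyloxy)-5-methoxyphenyl]-3-hydroxy-5,7,8-trimethoxy-4H-chromen-4-one F5. MeI/K2CO3 in acetone then gives 2-[2,4-bis(benzyloxy)-5-methoxyphenyl]-3,5,7,8-tetramethoxy-4H-chromen-4-one F6. Finally, BCl3 with pentamethylbenzene in CH2Cl2 (−78 → 0 °C) removes both benzyl groups and, through the boron chelate between the C4 carbonyl oxygen and O5, only the 5-methyl group, giving 13.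

**Step 4.**
- What may go wrong:
  - sluggish hydroperoxide addition to the very electron-rich, poorly soluble enone;
  - stalling at the dihydroflavonol stage;
  - closure at Cα instead of Cβ.
- Fallback: ring closure and C3 oxygenation are separated. It sets out from 5 and comes back at 7. Chalcone 5 is cyclodehydrogenated with catalytic I2 in DMSO at 120–130 °C to 2-[2,4-bis(benzyloxy)-5-methoxyphenyl]-7,8-dimethoxy-4H-chromen-4-one F7. Dimethyldioxirane in acetone/CH2Cl2 at 0 °C oxidises its C2=C3 bond to the racemic 2,3-epoxide F8, and a trace of p-TsOH opens this to flavonol 7.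

**Step 1.**
- What may go wrong:
  - cleavage stopping after the chelated ortho methoxy group;
  - cleavage spreading to the 5-methoxy group once aluminium can bridge O4 and O5.
- Fallback: all three methyl groups are stripped and the pattern is rebuilt one oxygen at a time, using graded acidity and hydrogen bonding. It sets out from 1 and comes back at 3. Excess BBr3 (CH2Cl2, −78 °C → rt) gives 2,4,5-trihydroxybenzaldehyde F9. BnBr (1 equiv) with NaHCO3 in DMF at 40 °C alkylates the most acidic hydroxyl, para to the aldehyde, giving 4-(benzyloxy)-2,5-dihydroxybenzaldehyde F10. MeI (1 equiv) with K2CO3 in acetone at rt methylates the free 5-hydroxyl in preference to the hydrogen-bonded 2-hydroxyl, giving 4-(benzyloxy)-2-hydroxy-5-methoxybenzaldehyde F11. Forcing benzylation (BnBr, K2CO3, DMF, 60 °C) then gives 3.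

**Further compounds**
F1 | step 8 | 2-hydroxy-3,4,6-trimethoxyacetophenone (purchased) | CC(=O)c1c(OC)cc(OC)c(OC)c1O
F2 | step 8 | (E)-3-[2,4-bis(benzyloxy)-5-methoxyphenyl]-1-(2-hydroxy-3,4,6-trimethoxyphenyl)prop-2-en-1-one | COc1cc(/C=C/C(=O)c2c(OC)cc(OC)c(OC)c2O)c(OCc2ccccc2)cc1OCc1ccccc1
F3 | step 8 | 2-[2,4-bis(benzyloxy)-5-methoxyphenyl]-5,7,8-trimethoxy-4H-chromen-4-one | COc1cc(-c2cc(=O)c3c(OC)cc(OC)c(OC)c3o2)c(OCc2ccccc2)cc1OCc1ccccc1
F4 | step 8 | racemic 2,3-epoxide of F3 (cis-fused oxirane across C2–C3, one enantiomer drawn) | O=C1[C@@H]2O[C@]2(c3cc(OC)c(OCc4ccccc4)cc3OCc3ccccc3)Oc2c1c(OC)cc(OC)c2OC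
F5 | step 8 | 2-[2,4-bis(benzyloxy)-5-methoxyphenyl]-3-hydroxy-5,7,8-trimethoxy-4H-chromen-4-one | COc1cc(-c2oc3c(OC)c(OC)cc(OC)c3c(=O)c2O)c(OCc2ccccc2)cc1OCc1ccccc1
F6 | step 8 | 2-[2,4-bis(benzyloxy)-5-methoxyphenyl]-3,5,7,8-tetramethoxy-4H-chromen-4-one | COc1cc(-c2oc3c(OC)c(OC)cc(OC)c3c(=O)c2OC)c(OCc2ccccc2)cc1OCc1ccccc1
F7 | step 4 | 2-[2,4-bis(benzyloxy)-5-methoxyphenyl]-7,8-dimethoxy-4H-chromen-4-one | COc1cc(-c2cc(=O)c3ccc(OC)c(OC)c3o2)c(OCc2ccccc2)cc1OCc1ccccc1
F8 | step 4 | racemic 2,3-epoxide of F7 (cis-fused oxirane across C2–C3, one enantiomer drawn) | O=C1[C@@H]2O[C@]2(c3cc(OC)c(OCc4ccccc4)cc3OCc3ccccc3)Oc2c1ccc(OC)c2OC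
F9 | step 1 | 2,4,5-trihydroxybenzaldehyde | O=Cc1cc(O)c(O)cc1O
F10 | step 1 | 4-(benzyloxy)-2,5-dihydroxybenzaldehyde | O=Cc1cc(O)c(OCc2ccccc2)cc1O
F11 | step 1 | 4-(benzyloxy)-2-hydroxy-5-methoxybenzaldehyde | COc1cc(C=O)c(O)cc1OCc1ccccc1
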